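**Retrosynthetic overview**

1. The strategy rests on ring A of the bicyclo[3.3.1]nonane: C5 is the carbon between the C4 and C9 carbonyls of the trione ring B, C6 is an unsubstituted CH2 and C7 carries an epimerisable carbon substituent. C5–C6 is therefore cut as an intramolecular Michael addition onto an acrylate (C6=C7–CO2Me) held on C8.
2. The geranyl chain on C7 is cut next to its CH2: C7–CH2–ZnI plus (E)-1-iodo-2,6-dimethylhepta-1,5-diene (Negishi coupling), the CH2 coming from the ester by reduction.
3. The vicinal quaternary pair C1/C8 is cut by a dearomatising ortho-Claisen rearrangement of the para O-allyl ether of a 3,5-diprenylated acylphloroglucinol. Alkene geometry and a chair transition state fix the relative configuration; a chiral guanidinium catalyst is meant to fix the absolute one.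
4. The ether comes from Mitsunobu coupling of the acylphloroglucinol (Friedel–Crafts acylation, double C-prenylation) with a stereodefined (E)-2-(hydroxymethyl)acrylate (enol tosylate, then Negishi coupling).
5. Ring order: ring B is the phloroglucinol carbocycle, dearomatised in the Claisen step; ring A is closed last, by the Michael addition.

Key step: step 11

Remark on the chemistry: atom numbers C1–C9 are those of the bicyclic core of the target and are used for the open precursors too. The phenol hydroxyl between the two prenyl groups (para to the aroyl group) is assumed to be the most acidic and hence the site of etherification. The phenol is carried as a tosylate instead of a silyl ether because it must survive AlCl3 and alkoxide. The O-methyl enol ether is drawn as the C4–OMe isomer.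

**Route**

Step 1
Reactants: 1 methyl 3-hydroxypropanoate
Product: 2 methyl 3-[(tert-butyldimethylsilyl)oxy]propanoate
Conditions: TBSCl, imidazole, CH2Cl2, 0 to 20 °C
Reagents that add atoms: tert-butyldimethylsilyl chloride, CC(C)(C)[Si](C)(C)Cl
Why: Standard silylation of a primary alcohol masks the hydroxyl that later becomes the allylic ether carbon C6.

Step 2
Reactants: 2 methyl 3-[(tert-butyldimethylsilyl)oxy]propanoate
Product: 3 methyl 2-{[(tert-butyldimethylsilyl)oxy]methyl}-3-oxobutanoate (racemic; the centre is erased in step 3)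
Conditions: LiN(i-Pr)2, THF, −78 °C; N-methoxy-N-methylacetamide, −78 to −20 °C; aq. NH4Cl
Reagents that add atoms: N-methoxy-N-methylacetamide, CC(=O)N(C)OC
Why: Crossed Claisen-type C-acylation of the ester enolate by an N-methoxy-N-methylamide, whose chelated tetrahedral adduct persists until work-up so the β-keto ester does not quench the enolate; at −78 °C acylation should outrun loss of silanolate.

Step 3
Reactants: 3 methyl 2-{[(tert-butyldimethylsilyl)oxy]methyl}-3-oxobutanoate
Product: 4 methyl (2E)-2-{[(tert-butyldimethylsilyl)oxy]methyl}-3-(tosyloxy)but-2-enoate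
Conditions: TsCl, N-methylimidazole, Et3N, MeCN, 0 to 20 °C
Reagents that add atoms: 4-toluenesulfonyl chloride, Cc1ccc(cc1)S(Cl)(=O)=O
Why: O-Sulfonylation of the amine-generated, non-chelated enolate is known for α-substituted β-keto esters to give the (E)-enol tosylate (tosyloxy trans to the ester), which fixes the alkene geometry that the next coupling retains.

Step 4
Reactants: 4 methyl (2E)-2-{[(tert-butyldimethylsilyl)oxy]methyl}-3-(tosyloxy)but-2-enoate, 5 5-bromo-2-methylpent-2-ene
Product: 7 methyl (2E)-2-{[(tert-butyldimethylsilyl)oxy]methyl}-3,7-dimethylocta-2,6-dienoate, via homoprenylzinc bromide 6 (not isolated)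
Conditions: 5, Zn dust, LiCl, THF, 50 °C; then 4, PdCl2(dppf) (5 mol %), THF, 50 °C
Reagents that add atoms: none
Why: Negishi coupling of an activated alkenyl tosylate with a primary alkylzinc halide goes with retention, so the homoprenyl chain ends up cis to the silyloxymethyl group and the methyl group cis to the ester.

Step 5
Reactants: 7 methyl (2E)-2-{[(tert-butyldimethylsilyl)oxy]methyl}-3,7-dimethylocta-2,6-dienoate
Product: 8 methyl (2E)-2-(hydroxymethyl)-3,7-dimethylocta-2,6-dienoate (CH2OH cis to the homoprenyl chain)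
Conditions: HF·pyridine, THF, 0 to 20 °C
Reagents that add atoms: none
Why: Fluoride cleavage of the primary silyl ether leaves the ester and both alkenes untouched, and a geminal hydroxymethyl ester cannot lactonise.

Step 6
Reactants: 9 3-hydroxybenzoic acid
Product: 10 3-(tosyloxy)benzoic acid
Conditions: TsCl, aq. NaOH, THF, 0 to 20 °C; then HCl
Reagents that add atoms: 4-toluenesulfonyl chloride, Cc1ccc(cc1)S(Cl)(=O)=O
Why: Schotten–Baumann sulfonylation of the phenoxide (any mixed anhydride at the carboxylate hydrolyses back) installs an aryl sulfonate that should tolerate AlCl3, cold aqueous alkali, hindered alkoxide, hydride and zerovalent palladium and is removed by hot hydroxide at the end.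

Step 7
Reactants: 10 3-(tosyloxy)benzoic acid, 11 phloroglucinol
Product: 13 3-(2,4,6-trihydroxybenzoyl)phenyl 4-methylbenzenesulfonate, via acid chloride 12 (not isolated)
Conditions: (COCl)2, DMF (cat.), CH2Cl2, 20 °C; evaporate; then 11, AlCl3, PhNO2, 60 °C; aq. HCl
Reagents that add atoms: none
Why: Friedel–Crafts C-acylation of phloroglucinol, whose three ring carbons are equivalent, so regiochemistry is not an issue, and the first acyl group deactivates the ring towards a second.

Step 8
Reactants: 13 3-(2,4,6-trihydroxybenzoyl)phenyl 4-methylbenzenesulfonate, 14 prenyl bromide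
Product: 15 3-[2,4,6-trihydroxy-3,5-bis(3-methylbut-2-en-1-yl)benzoyl]phenyl 4-methylbenzenesulfonate
Conditions: 14 (2.1 equiv), 5% aq. KOH, 0 °C
Reagents that add atoms: none
Why: C-Alkylation of the acylphloroglucinol anion with an allylic bromide in water, where the hydrogen-bonded phenoxide oxygens favour attack through carbon, fills the two free ring positions; the reaction is stopped before a third, dearomatising prenylation.

Step 9
Reactants: 15 3-[2,4,6-trihydroxy-3,5-bis(3-methylbut-2-en-1-yl)benzoyl]phenyl 4-methylbenzenesulfonate, 8 methyl (2E)-2-(hydroxymethyl)-3,7-dimethylocta-2,6-dienoate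
Product: 16 methyl (2E)-2-({3,5-dihydroxy-2,6-bis(3-methylbut-2-en-1-yl)-4-[3-(tosyloxy)benzoyl]phenoxy}methyl)-3,7-dimethylocta-2,6-dienoate
Conditions: PPh3, DIAD, THF, 0 to 20 °C
Reagents that add atoms: none
Why: Mitsunobu etherification should occur at the most acidic hydroxyl, the one para to the aroyl group (the ortho hydroxyls are hydrogen-bonded to the ketone), and the fully substituted β-carbon of 8 leaves only direct SN2 displacement at CH2, so the alkene geometry is carried into the ether.

Step 10
Reactants: 16 methyl (2E)-2-({3,5-dihydroxy-2,6-bis(3-methylbut-2-en-1-yl)-4-[3-(tosyloxy)benzoyl]phenoxy}methyl)-3,7-dimethylocta-2,6-dienoate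
Product: 17 methyl (3R)-3-{(1R)-2,4-dihydroxy-1,5-bis(3-methylbut-2-en-1-yl)-6-oxo-3-[3-(tosyloxy)benzoyl]cyclohexa-2,4-dien-1-yl}-3,7-dimethyl-2-methylideneoct-6-enoate
Conditions: N,N'-bis[trans-2-(2-phenyl-1H-pyrrol-1-yl)cyclohexyl]guanidinium tetrakis[3,5-bis(trifluoromethyl)phenyl]borate (20 mol %; single antipode chosen to give 17, see Why), hexanes/toluene, 40 °C
Reagents that add atoms: none
Why: Proposed new method: a [3,3]-sigmatropic shift from the ether oxygen to one of the two prenylated ortho carbons forms C1–C8 and both quaternary centres at once, the dienone tautomerising to the stable enolised trione; the relative configuration follows from the chair transition state, in which the (E)-alkene places the homoprenyl chain axial and anti to the C1 prenyl group and the methyl group equatorial; the absolute configuration requires the C2-symmetric guanidinium ion, hydrogen-bonded to the ether oxygen and the acrylate carbonyl of the polarised transition state, to distinguish the two enantiotopic ortho carbons, for which no predictive model exists, so the catalyst antipode has to be chosen by a test run; the closest known reactions are the guanidinium-catalysed enantioselective Claisen rearrangement of ester-substituted allyl vinyl ethers and O-allyl β-keto esters and the thermal dearomatising ortho-Claisen rearrangement of acylphloroglucinol allyl ethers.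

Step 11
Reactants: 17 methyl (3R)-3-{(1R)-2,4-dihydroxy-1,5-bis(3-methylbut-2-en-1-yl)-6-oxo-3-[3-(tosyloxy)benzoyl]cyclohexa-2,4-dien-1-yl}-3,7-dimethyl-2-methylideneoct-6-enoate
Product: 18 methyl (1S,5S,7R,8S)-4-hydroxy-8-methyl-1,5-bis(3-methylbut-2-en-1-yl)-8-(4-methylpent-3-en-1-yl)-2,9-dioxo-3-[3-(tosyloxy)benzoyl]bicyclo[3.3.1]non-3-ene-7-carboxylate
Conditions: KOt-Bu (2.3 equiv), t-BuOH/THF, 0 to 40 °C; then cold 1 M HCl
Reagents that add atoms: none
Why: The anion of 17 is a vinylogous carboxylate whose C5 carbon, flanked by the C4 and C9 oxygens, adds to the unsubstituted acrylate terminus C6 in an intramolecular Michael addition, and the resulting C7 ester enolate is protonated by tert-butanol. The closest known reaction is the base-mediated annulation of dearomatised acylphloroglucinols onto acrylate and enal acceptors to give bicyclo[3.3.1]nonane-2,4,9-triones. Ring A (C1–C8–C7–C6–C5–C9) closes in a 6-endo-trig mode by forming C5–C6. C5 is set by the tether, because the acrylate hangs from C8 on one face of the dienone and can reach C5 only on that face; C7 is set by thermodynamic control, the excess alkoxide re-forming the ester enolate (and, through retro-Michael and Michael steps, the open form) until the ester sits equatorial on the chair of ring A, cis to the axial C8 methyl group, whereas kinetic protonation from the open outer face would leave it axial. The step needs attack through C5 and not through C3 or oxygen: O-adducts revert under the conditions, and a C3 adduct would carry only a simple diketonate anion, less stabilised than the 2-acyl-1,3-diketonate formed through C5, so reversibility should funnel material to 18. Hindered alkoxide in its alcohol is used because carbonate does not exchange an ester α-proton in an already anionic molecule, while tert-butoxide should spare the aryl sulfonate and the methyl ester.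

Step 12
Reactants: 18 methyl (1S,5S,7R,8S)-4-hydroxy-8-methyl-1,5-bis(3-methylbut-2-en-1-yl)-8-(4-methylpent-3-en-1-yl)-2,9-dioxo-3-[3-(tosyloxy)benzoyl]bicyclo[3.3.1]non-3-ene-7-carboxylate
Product: 19 3-{[(1S,5S,7R,8S)-4-hydroxy-7-(hydroxymethyl)-8-methyl-1,5-bis(3-methylbut-2-en-1-yl)-8-(4-methylpent-3-en-1-yl)-2,9-dioxobicyclo[3.3.1]non-3-en-3-yl]carbonyl}phenyl 4-methylbenzenesulfonate
Conditions: i-Bu2AlH (4.5 equiv), CH2Cl2, −78 to −40 °C; aq. potassium sodium tartrate
Reagents that add atoms: none
Why: Chemoselective ester reduction: the first equivalent turns the enolised trione into an aluminium chelate that resists hydride, the rest reduces the ester to the primary alcohol, and the C9 ketone, flanked by two quaternary carbons, should be too hindered to bind the bulky alane at low temperature; reduction precedes O-methylation because the methyl enol ether would expose two vinylogous ester carbonyls.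

Step 13
Reactants: 19 3-{[(1S,5S,7R,8S)-4-hydroxy-7-(hydroxymethyl)-8-methyl-1,5-bis(3-methylbut-2-en-1-yl)-8-(4-methylpent-3-en-1-yl)-2,9-dioxobicyclo[3.3.1]non-3-en-3-yl]carbonyl}phenyl 4-methylbenzenesulfonate
Product: 20 the C4 methyl enol ether of 19, (1S,5S,7R,8S)-7-(hydroxymethyl)-4-methoxy analogue
Conditions: TMSCHN2, toluene/MeOH, 0 °C
Reagents that add atoms: (trimethylsilyl)diazomethane, C[Si](C)(C)C=[N+]=[N-]
Why: Diazoalkane O-methylation touches only the acidic enol, not the primary alcohol, and is expected at the less hindered C4 oxygen; the regiochemistry is immaterial because step 18 removes the methyl group.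

Step 14
Reactants: 20 the C4 methyl enol ether of 19
Product: 21 the primary iodide, (1S,5S,7R,8S)-7-(iodomethyl)-4-methoxy analogue
Conditions: PPh3, imidazole, I2, CH2Cl2, 0 to 20 °C
Reagents that add atoms: iodine, II
Why: Appel-type iodination by SN2 displacement of the primary alkoxyphosphonium ion; the vinylogous ester, the C9 ketone and the sulfonate are inert.

Step 15
Reactants: 22 6-methylhept-5-en-2-one
Product: 24 6-methylhept-5-en-1-yne, via enol phosphate 23 (not isolated)
Conditions: LiN(i-Pr)2 (1.05 equiv), THF, −78 °C; ClP(O)(OEt)2, −78 to 20 °C; then LiN(i-Pr)2 (2.3 equiv), −78 to 20 °C; H2O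
Reagents that add atoms: none
Why: Kinetic enolisation on the methyl side, O-phosphorylation and base-induced β-elimination of the enol phosphate is the standard conversion of a methyl ketone into a terminal alkyne.

Step 16
Reactants: 24 6-methylhept-5-en-1-yne
Product: 26 (1E)-1-iodo-2,6-dimethylhepta-1,5-diene, via alkenylalane 25 (not isolated)
Conditions: AlMe3 (2 equiv), Cp2ZrCl2 (25 mol %), CH2Cl2, 0 to 20 °C; then I2, THF, −30 to 0 °C
Reagents that add atoms: trimethylaluminium, C[Al](C)C; iodine, II
Why: Zirconium-catalysed methylalumination of a terminal alkyne is syn and puts aluminium on the terminal carbon, and iodinolysis goes with retention, which gives the (E)-iodide.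

Step 17
Reactants: 21 the primary iodide, 26 (1E)-1-iodo-2,6-dimethylhepta-1,5-diene
Product: 28 the O-methyl O-tosyl derivative of the target, via alkylzinc iodide 27 (not isolated)
Conditions: 21, Zn dust (I2-activated), DMA, 40 °C; then 26, PdCl2(dppf) (5 mol %), THF/DMA, 45 °C
Reagents that add atoms: none
Why: Zinc inserts into the primary C–I bond in the presence of ketone and vinylogous ester, and the Negishi sp3–sp2 coupling with the alkenyl iodide retains the (E)-geometry; dppf-ligated palladium suppresses β-hydride elimination and does not activate the aryl sulfonate.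

Step 18
Reactants: 28 the O-methyl O-tosyl derivative of the target
Product: 29 (1S,5S,7R,8S)-7-[(2E)-3,7-dimethylocta-2,6-dien-1-yl]-4-hydroxy-3-(3-hydroxybenzoyl)-8-methyl-1,5-bis(3-methylbut-2-en-1-yl)-8-(4-methylpent-3-en-1-yl)bicyclo[3.3.1]non-3-ene-2,9-dione
Conditions: KOH, dioxane/H2O, 90 °C; then 1 M HCl
Reagents that add atoms: potassium hydroxide, [K+].[OH-]
Why: Hydroxide cleaves the vinylogous methyl ester by addition–elimination at C4 (the C4 oxygen then comes from hydroxide) and the aryl tosylate by attack at sulfur in one operation; the product is held as its enolate/phenoxide during heating and no stereocentre is epimerisable.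

**Compound list**

1 | methyl 3-hydroxypropanoate | COC(=O)CCO | starting material
2 | methyl 3-[(tert-butyldimethylsilyl)oxy]propanoate | COC(=O)CCO[Si](C)(C)C(C)(C)C | intermediate
3 | methyl 2-{[(tert-butyldimethylsilyl)oxy]methyl}-3-oxobutanoate (racemic) | COC(=O)C(CO[Si](C)(C)C(C)(C)C)C(C)=O | intermediate
4 | methyl (2E)-2-{[(tert-butyldimethylsilyl)oxy]methyl}-3-(tosyloxy)but-2-enoate | COC(=O)/C(CO[Si](C)(C)C(C)(C)C)=C(\C)OS(=O)(=O)c1ccc(C)cc1 | intermediate
5 | 5-bromo-2-methylpent-2-ene | CC(C)=CCCBr | starting material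
6 | (4-methylpent-3-en-1-yl)zinc bromide | CC(C)=CCC[Zn]Br | intermediate
7 | methyl (2E)-2-{[(tert-butyldimethylsilyl)oxy]methyl}-3,7-dimethylocta-2,6-dienoate | COC(=O)/C(CO[Si](C)(C)C(C)(C)C)=C(\C)CCC=C(C)C | intermediate
8 | methyl (2E)-2-(hydroxymethyl)-3,7-dimethylocta-2,6-dienoate | COC(=O)/C(CO)=C(\C)CCC=C(C)C | intermediate
9 | 3-hydroxybenzoic acid | O=C(O)c1cccc(O)c1 | starting material
10 | 3-(tosyloxy)benzoic acid | Cc1ccc(cc1)S(=O)(=O)Oc1cccc(c1)C(=O)O | intermediate
11 | phloroglucinol | Oc1cc(O)cc(O)c1 | starting material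
12 | 3-(tosyloxy)benzoyl chloride | Cc1ccc(cc1)S(=O)(=O)Oc1cccc(c1)C(Cl)=O | intermediate
13 | 3-(2,4,6-trihydroxybenzoyl)phenyl 4-methylbenzenesulfonate | Cc1ccc(cc1)S(=O)(=O)Oc1cccc(c1)C(=O)c1c(O)cc(O)cc1O | intermediate
14 | prenyl bromide (1-bromo-3-methylbut-2-ene) | CC(C)=CCBr | starting material
15 | 3-[2,4,6-trihydroxy-3,5-bis(3-methylbut-2-en-1-yl)benzoyl]phenyl 4-methylbenzenesulfonate | Cc1ccc(cc1)S(=O)(=O)Oc1cccc(c1)C(=O)c1c(O)c(CC=C(C)C)c(O)c(CC=C(C)C)c1O | intermediate
16 | methyl (2E)-2-({3,5-dihydroxy-2,6-bis(3-methylbut-2-en-1-yl)-4-[3-(tosyloxy)benzoyl]phenoxy}methyl)-3,7-dimethylocta-2,6-dienoate | COC(=O)/C(COc1c(CC=C(C)C)c(O)c(C(=O)c2cccc(OS(=O)(=O)c3ccc(C)cc3)c2)c(O)c1CC=C(C)C)=C(\C)CCC=C(C)C | intermediate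
17 | methyl (3R)-3-{(1R)-2,4-dihydroxy-1,5-bis(3-methylbut-2-en-1-yl)-6-oxo-3-[3-(tosyloxy)benzoyl]cyclohexa-2,4-dien-1-yl}-3,7-dimethyl-2-methylideneoct-6-enoate (Michael precursor) | C=C(C(=O)OC)[C@](C)(CCC=C(C)C)[C@@]1(CC=C(C)C)C(=O)C(CC=C(C)C)=C(O)C(C(=O)c2cccc(OS(=O)(=O)c3ccc(C)cc3)c2)=C1O | intermediate
18 | methyl (1S,5S,7R,8S)-4-hydroxy-8-methyl-1,5-bis(3-methylbut-2-en-1-yl)-8-(4-methylpent-3-en-1-yl)-2,9-dioxo-3-[3-(tosyloxy)benzoyl]bicyclo[3.3.1]non-3-ene-7-carboxylate (ester equatorial on C7, cis to the axial C8 methyl) | COC(=O)[C@@H]1C[C@]2(CC=C(C)C)C(=O)[C@@](CC=C(C)C)(C(=O)C(C(=O)c3cccc(OS(=O)(=O)c4ccc(C)cc4)c3)=C2O)[C@@]1(C)CCC=C(C)C | intermediate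
19 | (1S,5S,7R,8S)-7-(hydroxymethyl) analogue of 18 (free enolised trione, aryl tosylate) | OC[C@@H]1C[C@]2(CC=C(C)C)C(=O)[C@@](CC=C(C)C)(C(=O)C(C(=O)c3cccc(OS(=O)(=O)c4ccc(C)cc4)c3)=C2O)[C@@]1(C)CCC=C(C)C | intermediate
20 | (1S,5S,7R,8S)-7-(hydroxymethyl)-4-methoxy enol ether of 19 | OC[C@@H]1C[C@]2(CC=C(C)C)C(=O)[C@@](CC=C(C)C)(C(=O)C(C(=O)c3cccc(OS(=O)(=O)c4ccc(C)cc4)c3)=C2OC)[C@@]1(C)CCC=C(C)C | intermediate
21 | (1S,5S,7R,8S)-7-(iodomethyl)-4-methoxy compound | IC[C@@H]1C[C@]2(CC=C(C)C)C(=O)[C@@](CC=C(C)C)(C(=O)C(C(=O)c3cccc(OS(=O)(=O)c4ccc(C)cc4)c3)=C2OC)[C@@]1(C)CCC=C(C)C | intermediate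
22 | 6-methylhept-5-en-2-one | CC(=O)CCC=C(C)C | starting material
23 | diethyl 6-methylhepta-1,5-dien-2-yl phosphate | C=C(CCC=C(C)C)OP(=O)(OCC)OCC | intermediate
24 | 6-methylhept-5-en-1-yne | C#CCCC=C(C)C | intermediate
25 | [(1E)-2,6-dimethylhepta-1,5-dien-1-yl]dimethylalumane | C[Al](C)/C=C(\C)CCC=C(C)C | intermediate
26 | (1E)-1-iodo-2,6-dimethylhepta-1,5-diene | I/C=C(\C)CCC=C(C)C | intermediate
27 | alkylzinc iodide from 21 (C7–CH2–ZnI) | I[Zn]C[C@@H]1C[C@]2(CC=C(C)C)C(=O)[C@@](CC=C(C)C)(C(=O)C(C(=O)c3cccc(OS(=O)(=O)c4ccc(C)cc4)c3)=C2OC)[C@@]1(C)CCC=C(C)C | intermediate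
28 | (1S,5S,7R,8S)-7-[(2E)-3,7-dimethylocta-2,6-dien-1-yl]-4-methoxy compound with the aryl tosylate in place | CC(C)=CCC/C(C)=C/C[C@@H]1C[C@]2(CC=C(C)C)C(=O)[C@@](CC=C(C)C)(C(=O)C(C(=O)c3cccc(OS(=O)(=O)c4ccc(C)cc4)c3)=C2OC)[C@@]1(C)CCC=C(C)C | intermediate
29 | (1S,5S,7R,8S)-7-[(2E)-3,7-dimethylocta-2,6-dien-1-yl]-4-hydroxy-3-(3-hydroxybenzoyl)-8-methyl-1,5-bis(3-methylbut-2-en-1-yl)-8-(4-methylpent-3-en-1-yl)bicyclo[3.3.1]non-3-ene-2,9-dione | CC(C)=CCC/C(C)=C/C[C@@H]1C[C@]2(CC=C(C)C)C(=O)[C@@](CC=C(C)C)(C(=O)C(C(=O)c3cccc(O)c3)=C2O)[C@@]1(C)CCC=C(C)C | target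

**Step count and risks**

Total: 18 steps. Longest linear sequence: 13 steps (steps 1–5, 9–14, 17, 18).

Steps most likely to fail:

1. Step 10 (Proposed new method). The catalyst may fail to distinguish the two enantiotopic ortho carbons, or may accelerate the rearrangement too little, so that uncatalysed, racemic rearrangement competes. Fallback with known chemistry: setting out from 16, the ether is rearranged thermally in toluene at 90 °C. This is an ordinary dearomatising ortho-Claisen rearrangement, with the relative configuration still set by alkene geometry and the chair transition state, and it gives racemic 17, that is 17 together with its enantiomer ent-17 F1. The racemate is resolved by preparative supercritical-fluid chromatography on a cellulose tris(3,5-dichlorophenylcarbamate) phase. The route is rejoined at 17.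

2. Step 11. Equilibration at C7 may stall, leaving the ester in the kinetically protonated axial arrangement, or forcing it may start to cleave the aryl sulfonate. Fallback: setting out from 17, the ring is closed with K2CO3 in MeOH at 20 °C, which needs no control at C7 and gives the 7-epimer of 18 F2, alone or mixed with 18. Reduction as in step 12 gives the 7-epimeric alcohol F3, and O-methylation as in step 13 gives its methyl enol ether F4. Dess–Martin periodinane oxidises this to the 7-epimeric aldehyde F5. Its α-proton is far more acidic than that of the ester, so DBU in CH2Cl2 at 20 °C should equilibrate it to the equatorial aldehyde F6. NaBH4 in MeOH at −20 °C then reduces only the aldehyde and returns the route at 20; any 19 or 20 carried along converges on the same aldehyde.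

3. Step 12. Chemoselectivity may be lost through hydride delivery to the C9 ketone beside the ester. Fallback: setting out from 18, both carbonyls are reduced on purpose with i-Bu2AlH (8 equiv, −78 to 0 °C) to the C9-carbinol diol F7 (either C9 epimer). TMSCHN2 gives the methyl enol ether F8. PPh3, I2 and imidazole convert only the primary alcohol into the iodide F9, the bridging carbinol being too hindered. Dess–Martin oxidation of the C9 carbinol then restores the ketone and returns the route at 21.

**Further compounds**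

F1 | step 10 | ent-17, methyl (3S)-3-{(1S)-2,4-dihydroxy-1,5-bis(3-methylbut-2-en-1-yl)-6-oxo-3-[3-(tosyloxy)benzoyl]cyclohexa-2,4-dien-1-yl}-3,7-dimethyl-2-methylideneoct-6-enoate | C=C(C(=O)OC)[C@@](C)(CCC=C(C)C)[C@]1(CC=C(C)C)C(=O)C(CC=C(C)C)=C(O)C(C(=O)c2cccc(OS(=O)(=O)c3ccc(C)cc3)c2)=C1O
F2 | step 11 | 7-epimer of 18 (ester on the inner face of ring A) | COC(=O)[C@H]1C[C@]2(CC=C(C)C)C(=O)[C@@](CC=C(C)C)(C(=O)C(C(=O)c3cccc(OS(=O)(=O)c4ccc(C)cc4)c3)=C2O)[C@@]1(C)CCC=C(C)C
F3 | step 11 | 7-epimer of 19 | OC[C@H]1C[C@]2(CC=C(C)C)C(=O)[C@@](CC=C(C)C)(C(=O)C(C(=O)c3cccc(OS(=O)(=O)c4ccc(C)cc4)c3)=C2O)[C@@]1(C)CCC=C(C)C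
F4 | step 11 | 7-epimer of 20 | OC[C@H]1C[C@]2(CC=C(C)C)C(=O)[C@@](CC=C(C)C)(C(=O)C(C(=O)c3cccc(OS(=O)(=O)c4ccc(C)cc4)c3)=C2OC)[C@@]1(C)CCC=C(C)C
F5 | step 11 | 7-epimeric C7 aldehyde (4-methoxy enol ether, aryl tosylate) | O=C[C@H]1C[C@]2(CC=C(C)C)C(=O)[C@@](CC=C(C)C)(C(=O)C(C(=O)c3cccc(OS(=O)(=O)c4ccc(C)cc4)c3)=C2OC)[C@@]1(C)CCC=C(C)C
F6 | step 11 | C7 aldehyde with the configuration of 20 (formyl equatorial) | O=C[C@@H]1C[C@]2(CC=C(C)C)C(=O)[C@@](CC=C(C)C)(C(=O)C(C(=O)c3cccc(OS(=O)(=O)c4ccc(C)cc4)c3)=C2OC)[C@@]1(C)CCC=C(C)C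
F7 | step 12 | 9-hydroxy analogue of 19 (configuration at C1, C5, C7, C8 as in 19; C9 carbinol, either epimer) | OC[C@@H]1C[C@]2(CC=C(C)C)C(O)[C@@](CC=C(C)C)(C(=O)C(C(=O)c3cccc(OS(=O)(=O)c4ccc(C)cc4)c3)=C2O)[C@@]1(C)CCC=C(C)C
F8 | step 12 | 9-hydroxy analogue of 20 | OC[C@@H]1C[C@]2(CC=C(C)C)C(O)[C@@](CC=C(C)C)(C(=O)C(C(=O)c3cccc(OS(=O)(=O)c4ccc(C)cc4)c3)=C2OC)[C@@]1(C)CCC=C(C)C
F9 | step 12 | 9-hydroxy analogue of 21 | IC[C@@H]1C[C@]2(CC=C(C)C)C(O)[C@@](CC=C(C)C)(C(=O)C(C(=O)c3cccc(OS(=O)(=O)c4ccc(C)cc4)c3)=C2OC)[C@@]1(C)CCC=C(C)C
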